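A direct plan would take ring A ready-made as 1-fluoro-3,5-dimethoxybenzene, acylate it to the diaryl ketone A1, methylenate to the 1,1-diarylethene A2, hydrogenate asymmetrically to A3, then brominate and acylate ring A, build the fluoroaryl 1,3-diketone A4 and close ring C by intramolecular SNAr before deprotection. Its weakest steps would be:
- the asymmetric hydrogenation of A2, because two aryl groups would have to be told apart on an alkene whose one ring is blocked at both ortho positions;
- the two electrophilic substitutions on ring A, because each would have to choose between two similarly activated C–H positions;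
- the SNAr closure, because the attacked carbon would be deactivated by two methoxy donors and crowded by the benzylic group.

Ring A would be built, not bought. Its alternating oxygenation (O on C8a, C7, C5; C or H on C8, C6, C4a) is that of one ketene plus two ynol ethers, so the ketene of (S)-3-arylbutanoic acid (C8a, C8) and two molecules of methoxyethyne (C7/C6, then C5/C4a) would be merged by a Danheiser benzannulation. One thermal cascade ending in a 6π electrocyclisation would give phenol 15, with the side chain already fixed between the future O1 and 7-OMe and one free ortho position. No arene C–H need be selected, the stereocentre would come from conjugate addition to an unhindered crotonate instead of a hindered alkene hydrogenation, and ring C would close at O1–C2 without SNAr.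

Key step: step 5

Remark: methoxyethyne (7) is taken to be too unstable to be a dependable catalogue item and is therefore made in step 3; the sense of induction in step 1 is assigned by analogy with linear (E)-enones, and the mirror-image ligand would be used if it proved opposite.

Step 1
Reactants: 1 [4-(propan-2-yloxy)phenyl]boronic acid; 2 tert-butyl (2E)-but-2-enoate
Product: 3 tert-butyl (3S)-3-[4-(propan-2-yloxy)phenyl]butanoate
Conditions: Rh(acac)(C2H4)2 (3 mol %), (R)-BINAP (3.3 mol %), 1 (2 equiv), dioxane/H2O 10:1, 100 °C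
Reagents that add atoms: none
Why: Hayashi–Miyaura asymmetric 1,4-addition, in which the aryl-rhodium BINAP species should add to one enantioface of the unhindered E-enoate and so set the S centre, the only stereocentre of the route (it is named R once ring A outranks the aryl group).

Step 2
Reactants: 3 tert-butyl (3S)-3-[4-(propan-2-yloxy)phenyl]butanoate
Product: 4 (3S)-3-[4-(propan-2-yloxy)phenyl]butanoic acid
Conditions: TFA/CH2Cl2 1:4, 0 °C → rt
Reagents that add atoms: none
Why: Acidolysis of a tert-butyl ester with loss of isobutene, which should leave the isopropyl aryl ether intact and cannot touch the stereocentre because it is β to the carbonyl group and not enolisable.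

Step 3
Reactants: 5 2-chloro-1,1-dimethoxyethane
Product: 7 methoxyethyne, via sodium methoxyethynide 6 (not isolated)
Conditions: NaNH2 (3 equiv), liquid NH3, −33 °C; cold saturated aqueous NH4Cl; distil into cold toluene and store at −20 °C
Reagents that add atoms: none
Why: Twofold amide-induced β-elimination (methanol, then hydrogen chloride) from the chloroacetal, the standard preparation of alkoxyalkynes, in which the third equivalent of base should hold the volatile alkyne as its acetylide until the cold quench.

Step 4
Reactants: 4 (3S)-3-[4-(propan-2-yloxy)phenyl]butanoic acid; 7 methoxyethyne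
Product: 10 3-methoxy-4-{(1S)-1-[4-(propan-2-yloxy)phenyl]ethyl}cyclobut-2-en-1-one as both C4 epimers, via acid chloride 8 (not isolated), via aldoketene 9 (not isolated)
Conditions: (COCl)2 (1.2 equiv), DMF (cat.), CH2Cl2, rt, evaporate; then 7 (3 equiv), Et3N (1.1 equiv, slow addition), Et2O, 0 °C → rt; filter
Reagents that add atoms: none
Why: Ketene–ynol ether [2+2] cycloaddition, in which the unsubstituted carbon of methoxyethyne should attack the carbonyl carbon of the aldoketene made by dehydrochlorination and the methoxy-stabilised zwitterion should close at the ketene α-carbon to give the 3-alkoxycyclobutenone; the new ring stereocentre is uncontrolled and is erased in step 5.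

Step 5
Reactants: 10 3-methoxy-4-{(1S)-1-[4-(propan-2-yloxy)phenyl]ethyl}cyclobut-2-en-1-one; 7 methoxyethyne
Product: 15 3,5-dimethoxy-2-{(1R)-1-[4-(propan-2-yloxy)phenyl]ethyl}phenol, via vinylketene 11 (not isolated), via alkenylcyclobutenone 12 (not isolated), via dienylketene 13 (not isolated), via cyclohexadienone 14 (not isolated)
Conditions: 7 (3 equiv), toluene, sealed tube, 80 → 130 °C
Reagents that add atoms: none
Why: Heating should open cyclobutenone 10 by 4π electrocyclic cleavage of its C1–C4 bond to the (2-methoxyvinyl)ketene 11, whose carbonyl carbon is attacked by the unsubstituted carbon of methoxyethyne; closure of the zwitterion at the ketene α-carbon gives alkenylcyclobutenone 12, a second 4π opening gives dienylketene 13, and a thermal disrotatory 6π electrocyclisation between the ketene carbon and the alkene terminus that carries the side chain closes the six-membered carbocycle 14, which enolises to phenol 15. The closest known reaction type is the Danheiser benzannulation of cyclobutenones with alkoxyalkynes to resorcinol monoethers, run here on a 3-alkoxycyclobutenone so that a phloroglucinol diether results. Ring A is thus closed by 6π electrocyclisation at the C8–C8a bond, after the alkyne carbons C4a and C5 have been inserted between C8a and C6. No stereocentre is created, since the sp3 ring carbon of 14 is lost on aromatisation, and the benzylic centre is a spectator: the alkyl group should rotate outward in the ring opening of 10, which keeps its C–H away from the ketene carbon and out of reach of a 1,5-hydrogen shift. The step needs both [2+2] events to join the ketene carbonyl carbon to the unsubstituted alkyne carbon (and no direct [4+2] across the vinylketene), which the polarisation of the ynol ether secures, and it needs the ketene to be trapped before it dimerises, which the excess of alkyne and the reversible ring opening favour. Methoxyethyne has no β-hydrogen and so cannot suffer the retro-ene loss of alkene that limits ethyl ynol ethers at this temperature.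

Step 6
Reactants: 15 3,5-dimethoxy-2-{(1R)-1-[4-(propan-2-yloxy)phenyl]ethyl}phenol
Product: 18 1-(2-hydroxy-4,6-dimethoxy-3-{(1R)-1-[4-(propan-2-yloxy)phenyl]ethyl}phenyl)ethan-1-one, via aryl acetate 16 (not isolated), via difluoroboron chelate 17 (not isolated)
Conditions: Ac2O (1.5 equiv), BF3·OEt2 (3 equiv), CH2Cl2, 0 → 25 °C; then NaOAc, MeOH/H2O, 60 °C
Reagents that add atoms: acetic anhydride, CC(=O)OC(C)=O
Why: Boron trifluoride-mediated O-acetylation and Fries-type ortho-acylation, in which the acetyl group should be delivered to the single free position ortho to the phenol oxygen and held there as the six-membered BF2 chelate, while the mild temperature and the absence of protic acid should spare the benzylic centre and the isopropyl ether.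

Step 7
Reactants: 18 1-(2-hydroxy-4,6-dimethoxy-3-{(1R)-1-[4-(propan-2-yloxy)phenyl]ethyl}phenyl)ethan-1-one; 19 4-methoxybenzaldehyde
Product: 22 3-hydroxy-5,7-dimethoxy-2-(4-methoxyphenyl)-8-{(1R)-1-[4-(propan-2-yloxy)phenyl]ethyl}-4H-chromen-4-one, via chalcone 20 (not isolated), via dihydroflavonol 21 (not isolated)
Conditions: 19 (1.2 equiv), KOH (50 % aq), EtOH, rt; then H2O2 (30 % aq, 4 equiv), 0 °C → rt; dilute HCl
Reagents that add atoms: hydrogen peroxide, OO
Why: Claisen–Schmidt condensation followed by Algar–Flynn–Oyamada oxidative cyclisation, in which the phenoxide should add 6-endo to the enone β-carbon (bond O1–C2), the enolate should be hydroxylated by peroxide and the dihydroflavonol should be dehydrogenated under the alkaline oxidising conditions; the benzylic centre carries no acidic hydrogen.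

Step 8
Reactants: 22 3-hydroxy-5,7-dimethoxy-2-(4-methoxyphenyl)-8-{(1R)-1-[4-(propan-2-yloxy)phenyl]ethyl}-4H-chromen-4-one
Product: 23 3,5-dihydroxy-8-[(1R)-1-(4-hydroxyphenyl)ethyl]-7-methoxy-2-(4-methoxyphenyl)-4H-chromen-4-one
Conditions: BCl3 (5 equiv), CH2Cl2, −78 → 0 °C; MeOH, then aqueous NaHCO3
Reagents that add atoms: none
Why: Lewis-acid ether cleavage, in which BCl3 should remove the secondary isopropyl ether much faster than a methyl ether and should demethylate only the 5-methoxy group through its six-membered chelate with the C4 carbonyl, leaving the 7- and 4'-methyl ethers and the benzylic centre untouched at low temperature.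

Compound list
1 | [4-(propan-2-yloxy)phenyl]boronic acid | CC(C)Oc1ccc(B(O)O)cc1 | starting material
2 | tert-butyl (2E)-but-2-enoate | C/C=C/C(=O)OC(C)(C)C | starting material
3 | tert-butyl (3S)-3-[4-(propan-2-yloxy)phenyl]butanoate | CC(C)(C)OC(=O)C[C@H](C)c1ccc(OC(C)C)cc1 | intermediate
4 | (3S)-3-[4-(propan-2-yloxy)phenyl]butanoic acid | OC(=O)C[C@H](C)c1ccc(OC(C)C)cc1 | intermediate
5 | 2-chloro-1,1-dimethoxyethane | COC(CCl)OC | starting material
6 | sodium methoxyethynide, formed in the flask | [Na+].[C-]#COC | intermediate
7 | methoxyethyne | C#COC | intermediate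
8 | (3S)-3-[4-(propan-2-yloxy)phenyl]butanoyl chloride, formed in the flask | ClC(=O)C[C@H](C)c1ccc(OC(C)C)cc1 | intermediate
9 | (3S)-3-[4-(propan-2-yloxy)phenyl]but-1-en-1-one (aldoketene), formed in the flask | O=C=C[C@H](C)c1ccc(OC(C)C)cc1 | intermediate
10 | 3-methoxy-4-{(1S)-1-[4-(propan-2-yloxy)phenyl]ethyl}cyclobut-2-en-1-one (both epimers at ring C4) | COC1=CC(=O)C1[C@H](C)c1ccc(OC(C)C)cc1 | intermediate
11 | (5S)-3-methoxy-5-[4-(propan-2-yloxy)phenyl]hexa-1,3-dien-1-one (vinylketene, alkene geometry not fixed), formed in the flask | O=C=CC(OC)=C[C@H](C)c1ccc(OC(C)C)cc1 | intermediate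
12 | 3-methoxy-4-{(3S)-1-methoxy-3-[4-(propan-2-yloxy)phenyl]but-1-en-1-yl}cyclobut-2-en-1-one (ring C4 undefined), formed in the flask | COC1=CC(=O)C1C(OC)=C[C@H](C)c1ccc(OC(C)C)cc1 | intermediate
13 | (7S)-3,5-dimethoxy-7-[4-(propan-2-yloxy)phenyl]octa-1,3,5-trien-1-one (dienylketene), formed in the flask | O=C=CC(OC)=CC(OC)=C[C@H](C)c1ccc(OC(C)C)cc1 | intermediate
14 | 3,5-dimethoxy-6-{(1S)-1-[4-(propan-2-yloxy)phenyl]ethyl}cyclohexa-2,4-dien-1-one (ring C6 undefined), formed in the flask | O=C1C=C(OC)C=C(OC)C1[C@H](C)c1ccc(OC(C)C)cc1 | intermediate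
15 | 3,5-dimethoxy-2-{(1R)-1-[4-(propan-2-yloxy)phenyl]ethyl}phenol | COc1cc(O)c([C@H](C)c2ccc(OC(C)C)cc2)c(OC)c1 | intermediate
16 | 3,5-dimethoxy-2-{(1R)-1-[4-(propan-2-yloxy)phenyl]ethyl}phenyl acetate, formed in the flask | COc1cc(OC(C)=O)c([C@H](C)c2ccc(OC(C)C)cc2)c(OC)c1 | intermediate
17 | difluoroboron chelate of ketone 18, with BF2 bridging the phenolate oxygen and the acetyl oxygen in a six-membered ring, formed in the flask | CC1=[O+][B-](F)(F)Oc2c1c(OC)cc(OC)c2[C@H](C)c1ccc(OC(C)C)cc1 | intermediate
18 | 1-(2-hydroxy-4,6-dimethoxy-3-{(1R)-1-[4-(propan-2-yloxy)phenyl]ethyl}phenyl)ethan-1-one | CC(=O)c1c(OC)cc(OC)c([C@H](C)c2ccc(OC(C)C)cc2)c1O | intermediate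
19 | 4-methoxybenzaldehyde | COc1ccc(C=O)cc1 | starting material
20 | (2E)-1-(2-hydroxy-4,6-dimethoxy-3-{(1R)-1-[4-(propan-2-yloxy)phenyl]ethyl}phenyl)-3-(4-methoxyphenyl)prop-2-en-1-one, formed in the flask | COc1ccc(/C=C/C(=O)c2c(OC)cc(OC)c([C@H](C)c3ccc(OC(C)C)cc3)c2O)cc1 | intermediate
21 | 3-hydroxy-5,7-dimethoxy-2-(4-methoxyphenyl)-8-{(1R)-1-[4-(propan-2-yloxy)phenyl]ethyl}-2,3-dihydro-4H-chromen-4-one (C2 and C3 undefined), formed in the flask | COc1ccc(C2Oc3c([C@H](C)c4ccc(OC(C)C)cc4)c(OC)cc(OC)c3C(=O)C2O)cc1 | intermediate
22 | 3-hydroxy-5,7-dimethoxy-2-(4-methoxyphenyl)-8-{(1R)-1-[4-(propan-2-yloxy)phenyl]ethyl}-4H-chromen-4-one | COc1ccc(-c2oc3c([C@H](C)c4ccc(OC(C)C)cc4)c(OC)cc(OC)c3c(=O)c2O)cc1 | intermediate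
23 | 3,5-dihydroxy-8-[(1R)-1-(4-hydroxyphenyl)ethyl]-7-methoxy-2-(4-methoxyphenyl)-4H-chromen-4-one | COc1ccc(-c2oc3c([C@H](C)c4ccc(O)cc4)c(OC)cc(O)c3c(=O)c2O)cc1 | target

Total step count: 8. Longest linear sequence: 7 (steps 1, 2, 4, 5, 6, 7, 8); step 3 is a one-step side branch.

Steps most likely to fail

Step 5. The vinylogous-ester cyclobutenone may be slow to ring-open, and methoxyethyne and ketene 11 may be lost to oligomers before they meet. The fallback sets out from acid 4 and reaches the same vinylketene by 1,4-dehydrochlorination instead of ring opening. Acid 4 would be homologated with 1,1'-carbonyldiimidazole, potassium methyl malonate and MgCl2 to methyl (5S)-3-oxo-5-[4-(propan-2-yloxy)phenyl]hexanoate F1. F1 would be converted with trimethyl orthoformate and catalytic H2SO4 in MeOH into methyl (2E,5S)-3-methoxy-5-[4-(propan-2-yloxy)phenyl]hex-2-enoate F2, which LiOH would saponify to (2E,5S)-3-methoxy-5-[4-(propan-2-yloxy)phenyl]hex-2-enoic acid F3. Oxalyl chloride would give (2E,5S)-3-methoxy-5-[4-(propan-2-yloxy)phenyl]hex-2-enoyl chloride F4. Slow addition of F4 to Et3N and 7 in toluene at 80 °C should give 11 by γ-deprotonation; 11 then runs on through 12, 13 and 14 and comes back to the route at phenol 15. Cyclobutenone 10, and with it step 4, is bypassed.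

Step 7. The oxidative cyclisation may take the five-membered pathway to the aurone, which a 6'-methoxy group on the chalcone is known to favour. The fallback sets out from ketone 18. Chalcone 20 would be isolated after the condensation with 19 and cyclised oxidatively with I2 (cat.) in DMSO at 120 °C to 5,7-dimethoxy-2-(4-methoxyphenyl)-8-{(1R)-1-[4-(propan-2-yloxy)phenyl]ethyl}-4H-chromen-4-one F5. F5 would be hydroxylated at C3 by lithiation with lithium diisopropylamide in THF at −78 °C, borylation with B(OMe)3 and oxidation with H2O2/AcOH, which comes back to the route at flavonol 22.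

Step 6. Ipso-protonation of the electron-rich ring may ionise the benzylic carbon, with loss of enantiopurity or of the side chain; acetylation may also occur between the two methoxy groups or on the side-chain arene. The fallback sets out from phenol 15 and uses no acid. Ortho-formylation with MgCl2, Et3N and paraformaldehyde in MeCN at reflux should give 2-hydroxy-4,6-dimethoxy-3-{(1R)-1-[4-(propan-2-yloxy)phenyl]ethyl}benzaldehyde F6. MeMgBr (2.2 equiv, THF, 0 °C) should give 2-(1-hydroxyethyl)-3,5-dimethoxy-6-{(1R)-1-[4-(propan-2-yloxy)phenyl]ethyl}phenol F7, and MnO2 in CH2Cl2 should oxidise the benzylic alcohol, which comes back to the route at ketone 18.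

Further compounds
F1 | step 5 | methyl (5S)-3-oxo-5-[4-(propan-2-yloxy)phenyl]hexanoate | COC(=O)CC(=O)C[C@H](C)c1ccc(OC(C)C)cc1
F2 | step 5 | methyl (2E,5S)-3-methoxy-5-[4-(propan-2-yloxy)phenyl]hex-2-enoate | COC(=O)/C=C(/OC)C[C@H](C)c1ccc(OC(C)C)cc1
F3 | step 5 | (2E,5S)-3-methoxy-5-[4-(propan-2-yloxy)phenyl]hex-2-enoic acid | OC(=O)/C=C(/OC)C[C@H](C)c1ccc(OC(C)C)cc1
F4 | step 5 | (2E,5S)-3-methoxy-5-[4-(propan-2-yloxy)phenyl]hex-2-enoyl chloride | ClC(=O)/C=C(/OC)C[C@H](C)c1ccc(OC(C)C)cc1
F5 | step 7 | 5,7-dimethoxy-2-(4-methoxyphenyl)-8-{(1R)-1-[4-(propan-2-yloxy)phenyl]ethyl}-4H-chromen-4-one | COc1ccc(-c2cc(=O)c3c(OC)cc(OC)c([C@H](C)c4ccc(OC(C)C)cc4)c3o2)cc1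
F6 | step 6 | 2-hydroxy-4,6-dimethoxy-3-{(1R)-1-[4-(propan-2-yloxy)phenyl]ethyl}benzaldehyde | O=Cc1c(OC)cc(OC)c([C@H](C)c2ccc(OC(C)C)cc2)c1O
F7 | step 6 | 2-(1-hydroxyethyl)-3,5-dimethoxy-6-{(1R)-1-[4-(propan-2-yloxy)phenyl]ethyl}phenol (carbinol carbon undefined) | CC(O)c1c(OC)cc(OC)c([C@H](C)c2ccc(OC(C)C)cc2)c1O
A1 | direct plan | [4-(benzyloxy)phenyl](2-fluoro-4,6-dimethoxyphenyl)methanone | COc1cc(F)c(C(=O)c2ccc(OCc3ccccc3)cc2)c(OC)c1
A2 | direct plan | 2-{1-[4-(benzyloxy)phenyl]ethenyl}-1-fluoro-3,5-dimethoxybenzene | C=C(c1ccc(OCc2ccccc2)cc1)c1c(F)cc(OC)cc1OC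
A3 | direct plan | 2-{(1R)-1-[4-(benzyloxy)phenyl]ethyl}-1-fluoro-3,5-dimethoxybenzene | COc1cc(OC)c([C@H](C)c2ccc(OCc3ccccc3)cc2)c(F)c1
A4 | direct plan | 2-(benzyloxy)-1-(3-{(1R)-1-[4-(benzyloxy)phenyl]ethyl}-2-fluoro-4,6-dimethoxyphenyl)-3-(4-methoxyphenyl)propane-1,3-dione | O=C(c1ccc(OC)cc1)C(OCc1ccccc1)C(=O)c1c(F)c([C@H](C)c2ccc(OCc3ccccc3)cc2)c(OC)cc1OC
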